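**Retrosynthetic overview**

1. Target (epiafzelechin-(4β→8)-catechin) ⇐ octabenzyl ether 18 by global hydrogenolysis; the lower unit is (+)-catechin (chiral pool, perbenzylated 15).
2. Key disconnection: the interflavan bond C4–C8' and the ring bond C2–C3 of the upper pyran ring (O1–C2–C3–C4–C4a–C8a) are made in one event from (2S,3S)-2-aryl-2,3-dihydrobenzofuran-3-carbaldehyde 12, in which the ring is still five-membered (O1–C2–C4–C4a–C8a) and C3 sits outside it as the formyl carbon.
3. Enabling feature: C4 is benzylic to the phloroglucinol A-ring (ortho to O1 and O5, para to O7) and C3 carries oxygen, so the C3(O)–C4(+) pair is a semipinacol retron; C2 (α-aryloxy, p-oxybenzylic) is the migrating carbon.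
4. Aldehyde 12 ⇐ 5-exo aryl-radical cyclisation of (S)-aryl 1-arylallyl ether 9; its single stereocentre (future C2) comes from Ir-catalysed asymmetric allylic etherification of iodophenol 7 with cinnamyl carbonate 5. C3 and C4 are then relayed from C2 in the key step.
5. Ring order: A- and B-rings bought; dihydrofuran ring (step 6); pyran C-ring by 5→6 ring expansion with simultaneous interflavan coupling (step 11); lower-unit rings from catechin.

Key step: step 11

Assumption: the antipode of the phosphoramidite ligand in step 5 is chosen so that the (S)-ether 9 results; the sense of induction is assigned by analogy and both ligand antipodes are available.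

**Step 1**
Reactants: 1 4-(benzyloxy)benzaldehyde; 2 ethyl (triphenylphosphoranylidene)acetate
Product: 3 ethyl (E)-3-[4-(benzyloxy)phenyl]prop-2-enoate
Conditions: toluene, 80 °C
Reagents that add atoms: none
Why: Wittig olefination with a stabilised ylide should give the E-cinnamate.

**Step 2**
Reactants: 3 ethyl (E)-3-[4-(benzyloxy)phenyl]prop-2-enoate
Product: 4 (E)-3-[4-(benzyloxy)phenyl]prop-2-en-1-ol
Conditions: DIBAL-H (2.2 equiv), CH2Cl2, −78 °C; Rochelle salt work-up
Reagents that add atoms: none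
Why: 1,2-reduction of the enoate with DIBAL-H should give the allylic alcohol without touching the alkene or the benzyl ether.

**Step 3**
Reactants: 4 (E)-3-[4-(benzyloxy)phenyl]prop-2-en-1-ol
Product: 5 (E)-3-[4-(benzyloxy)phenyl]prop-2-en-1-yl methyl carbonate
Conditions: ClCO2Me, pyridine, CH2Cl2, 0 °C
Reagents that add atoms: methyl chloroformate, COC(=O)Cl
Why: O-acylation of the primary allylic alcohol gives the carbonate leaving group needed for allyl-iridium formation.

**Step 4**
Reactants: 6 3,5-bis(benzyloxy)phenol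
Product: 7 3,5-bis(benzyloxy)-2-iodophenol
Conditions: NIS (1.0 equiv), CH2Cl2, −40 → 0 °C
Reagents that add atoms: N-iodosuccinimide, O=C1CCC(=O)N1I
Why: Electrophilic aromatic iodination is expected ortho to OH (C2), since the only other activated site (C4) is flanked by two benzyloxy groups.

**Step 5**
Reactants: 7 3,5-bis(benzyloxy)-2-iodophenol; 5 (E)-3-[4-(benzyloxy)phenyl]prop-2-en-1-yl methyl carbonate
Product: 9 1,5-bis(benzyloxy)-2-iodo-3-{[(1S)-1-[4-(benzyloxy)phenyl]prop-2-en-1-yl]oxy}benzene, via lithium aryloxide 8 (not isolated)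
Conditions: n-BuLi (1.0 equiv), THF, 0 °C; then 5, [Ir(cod)Cl]2 (2 mol %), BINOL-derived bis(1-phenylethyl)amine phosphoramidite (4 mol %, pre-activated with n-PrNH2), THF, 50 °C
Reagents that add atoms: none
Why: Iridium-catalysed asymmetric allylic etherification of an alkali aryloxide with a linear cinnamyl carbonate should give the branched ether, the new stereocentre (future C2) being set by the chiral Ir–phosphoramidite catalyst.

**Step 6**
Reactants: 9 1,5-bis(benzyloxy)-2-iodo-3-{[(1S)-1-[4-(benzyloxy)phenyl]prop-2-en-1-yl]oxy}benzene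
Product: 10 1-{[(2S,3R)-4,6-bis(benzyloxy)-2-[4-(benzyloxy)phenyl]-2,3-dihydro-1-benzofuran-3-yl]methoxy}-2,2,6,6-tetramethylpiperidine
Conditions: Bu3SnH (3 equiv, in portions), TEMPO (6 equiv), benzene, 70 °C
Reagents that add atoms: TEMPO, CC1(C)CCCC(C)(C)N1[O]
Why: 5-exo-trig aryl-radical cyclisation with nitroxide trapping of the primary radical should close the dihydrofuran ring, the C3 centre being set trans to the 2-aryl group (substrate control, aryl pseudo-equatorial in a chair-like transition state).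

**Step 7**
Reactants: 10 1-{[(2S,3R)-4,6-bis(benzyloxy)-2-[4-(benzyloxy)phenyl]-2,3-dihydro-1-benzofuran-3-yl]methoxy}-2,2,6,6-tetramethylpiperidine
Product: 11 [(2S,3R)-4,6-bis(benzyloxy)-2-[4-(benzyloxy)phenyl]-2,3-dihydro-1-benzofuran-3-yl]methanol
Conditions: Zn dust, AcOH/THF/H2O (3:1:1), 50 °C; any minor cis isomer removed by chromatography
Reagents that add atoms: none
Why: Zinc-mediated reductive N–O cleavage of the alkoxyamine should free the primary alcohol without affecting benzyl ethers or stereocentres.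

**Step 8**
Reactants: 11 [(2S,3R)-4,6-bis(benzyloxy)-2-[4-(benzyloxy)phenyl]-2,3-dihydro-1-benzofuran-3-yl]methanol
Product: 12 (2S,3S)-4,6-bis(benzyloxy)-2-[4-(benzyloxy)phenyl]-2,3-dihydro-1-benzofuran-3-carbaldehyde
Conditions: Dess–Martin periodinane, CH2Cl2, 0 °C → rt; used without chromatography
Reagents that add atoms: none
Why: Dess–Martin oxidation should give the α-aryl aldehyde under near-neutral conditions, the 2,3-trans isomer being the thermodynamically favoured one.

**Step 9**
Reactants: 13 (+)-catechin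
Product: 14 (2R,3S)-5,7-bis(benzyloxy)-2-[3,4-bis(benzyloxy)phenyl]chroman-3-ol (5,7,3',4'-tetra-O-benzylcatechin)
Conditions: BnBr (4.4 equiv), K2CO3, DMF, 0 °C → rt
Reagents that add atoms: benzyl bromide, BrCc1ccccc1
Why: Williamson etherification with carbonate base should benzylate only the four phenolic hydroxyls and leave the stereocentres untouched.

**Step 10**
Reactants: 14 5,7,3',4'-tetra-O-benzylcatechin
Product: 15 (2R,3S)-3,5,7-tris(benzyloxy)-2-[3,4-bis(benzyloxy)phenyl]chromane (penta-O-benzylcatechin)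
Conditions: NaH, BnBr, Bu4NI (cat.), DMF, 0 °C → rt
Reagents that add atoms: benzyl bromide, BrCc1ccccc1
Why: Williamson etherification of the secondary alcohol removes the only O–H that could intercept the oxocarbenium ion in step 11.

**Step 11**
Reactants: 12 (2S,3S)-4,6-bis(benzyloxy)-2-[4-(benzyloxy)phenyl]-2,3-dihydro-1-benzofuran-3-carbaldehyde; 15 penta-O-benzylcatechin
Product: 18 5,7,4'-tri-O-benzylepiafzelechin-(4β→8)-3,5,7,3',4'-penta-O-benzylcatechin (upper unit 2R,3R,4R with free 3-OH; lower unit 2R,3S), via 3-silyloxyflavan-4-yl cation triflate 16 (not isolated), via dimer 3-O-trimethylsilyl ether 17 (not isolated)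
Conditions: TMSOTf (1.1 equiv), 4 Å MS, CH2Cl2 (0.005 M in 12), −78 °C, 15 min; then 15 (3 equiv), −78 → −40 °C; sat. aq. NaHCO3; then K2CO3 (cat.), MeOH/THF, rt
Reagents that add atoms: none
Why: Proposed new method: O-silylation of the aldehyde gives a silyloxocarbenium ion in which the C2–C3 σ-bond of the dihydrofuran (C2 is an α-aryloxy, p-benzyloxybenzylic carbon and so a good migrating group) shifts to the carbonyl carbon with retention at C2, releasing the 2,4,6-trioxygenated benzylic cation 16; the closest known reaction types are the Lewis-acid semipinacol/Meinwald 1,2-shift, run here in the reverse (carbonyl-to-cation) sense as in the first stage of the acid-catalysed aldehyde–ketone rearrangement, and the TMSOTf-mediated flavan-4-yl cation/arene coupling used for B-type proanthocyanidins. The pyran ring is not closed by cyclisation but by this suprafacial [1,2]-alkyl shift, which enlarges the five-membered O-heterocycle to the six-membered one through a three-centre bridged transition state. C2 is carried over from step 5; C3 is set in the shift, where the bulky O-silyl group should take the exo position of the bicyclo[3.1.0]-like transition state while the aryl group on the migrating carbon stays anti to the formyl carbon (trans-aldehyde), which places OSiMe3 cis to the 2-aryl group. C4 is set when C8 of 15 adds to the planar cation anti to the 3-OSiMe3 group (3,4-trans, 2,4-trans), the usual outcome for 2,3-cis flavan-4-yl cations. The step needs the C-shift to win over a 1,2-hydride shift from C3 (which would lead to an aromatised 3-(silyloxymethyl)benzofuran) and over bimolecular attack of 15 on the activated aldehyde, and it needs C8 rather than C6 attack. The first should be helped by the cation-stabilising O and aryl substituents on the migrating carbon and by the stability of 16, the second is avoided by generating 16 at high dilution before 15 is added, and the third is the usual preference of 5,7-di-O-benzylflavans.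

**Step 12**
Reactants: 18 5,7,4'-tri-O-benzylepiafzelechin-(4β→8)-3,5,7,3',4'-penta-O-benzylcatechin
Product: 19 Gambiriin C
Conditions: H2 (1 atm), Pd(OH)2/C, THF/MeOH/H2O, rt
Reagents that add atoms: none
Why: Catalytic hydrogenolysis of the eight benzyl ethers should free all phenols and the lower 3-OH under neutral conditions that leave the interflavan bond and the four C–O/C–C stereocentres untouched.

**Compound list**

1 | 4-(benzyloxy)benzaldehyde | O=Cc1ccc(OCc2ccccc2)cc1 | starting material
2 | ethyl (triphenylphosphoranylidene)acetate | CCOC(=O)C=P(c1ccccc1)(c1ccccc1)c1ccccc1 | starting material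
3 | ethyl (E)-3-[4-(benzyloxy)phenyl]prop-2-enoate | CCOC(=O)/C=C/c1ccc(OCc2ccccc2)cc1 | intermediate
4 | (E)-3-[4-(benzyloxy)phenyl]prop-2-en-1-ol | OC/C=C/c1ccc(OCc2ccccc2)cc1 | intermediate
5 | (E)-3-[4-(benzyloxy)phenyl]prop-2-en-1-yl methyl carbonate | COC(=O)OC/C=C/c1ccc(OCc2ccccc2)cc1 | intermediate
6 | 3,5-bis(benzyloxy)phenol | Oc1cc(OCc2ccccc2)cc(OCc2ccccc2)c1 | starting material
7 | 3,5-bis(benzyloxy)-2-iodophenol | Oc1cc(OCc2ccccc2)cc(OCc2ccccc2)c1I | intermediate
8 | lithium 3,5-bis(benzyloxy)-2-iodophenoxide | [Li+].[O-]c1cc(OCc2ccccc2)cc(OCc2ccccc2)c1I | intermediate (not isolated)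
9 | 1,5-bis(benzyloxy)-2-iodo-3-{[(1S)-1-[4-(benzyloxy)phenyl]prop-2-en-1-yl]oxy}benzene | C=C[C@H](Oc1cc(OCc2ccccc2)cc(OCc2ccccc2)c1I)c1ccc(OCc2ccccc2)cc1 | intermediate
10 | 1-{[(2S,3R)-4,6-bis(benzyloxy)-2-[4-(benzyloxy)phenyl]-2,3-dihydro-1-benzofuran-3-yl]methoxy}-2,2,6,6-tetramethylpiperidine (2,3-trans) | C(c1ccccc1)Oc1ccc(cc1)[C@H]1Oc2cc(OCc3ccccc3)cc(OCc3ccccc3)c2[C@@H]1CON1C(C)(C)CCCC1(C)C | intermediate
11 | [(2S,3R)-4,6-bis(benzyloxy)-2-[4-(benzyloxy)phenyl]-2,3-dihydro-1-benzofuran-3-yl]methanol (2,3-trans) | C(c1ccccc1)Oc1ccc(cc1)[C@H]1Oc2cc(OCc3ccccc3)cc(OCc3ccccc3)c2[C@@H]1CO | intermediate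
12 | (2S,3S)-4,6-bis(benzyloxy)-2-[4-(benzyloxy)phenyl]-2,3-dihydro-1-benzofuran-3-carbaldehyde (2,3-trans) | C(c1ccccc1)Oc1ccc(cc1)[C@H]1Oc2cc(OCc3ccccc3)cc(OCc3ccccc3)c2[C@@H]1C=O | intermediate
13 | (+)-catechin, (2R,3S) | O[C@H]1Cc2c(O)cc(O)cc2O[C@@H]1c1ccc(O)c(O)c1 | starting material
14 | 5,7,3',4'-tetra-O-benzyl-(+)-catechin, (2R,3S) | O[C@H]1Cc2c(OCc3ccccc3)cc(OCc3ccccc3)cc2O[C@@H]1c1ccc(OCc2ccccc2)c(OCc2ccccc2)c1 | intermediate
15 | 3,5,7,3',4'-penta-O-benzyl-(+)-catechin, (2R,3S) | C(c1ccccc1)O[C@H]1Cc2c(OCc3ccccc3)cc(OCc3ccccc3)cc2O[C@@H]1c1ccc(OCc2ccccc2)c(OCc2ccccc2)c1 | intermediate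
16 | (2R,3R)-5,7-bis(benzyloxy)-2-[4-(benzyloxy)phenyl]-3-(trimethylsilyloxy)chroman-4-ylium trifluoromethanesulfonate (2,3-cis) | C(c1ccccc1)Oc1ccc(cc1)[C@H]2Oc3cc(OCc4ccccc4)cc(OCc4ccccc4)c3[CH+][C@H]2O[Si](C)(C)C.[O-]S(=O)(=O)C(F)(F)F | intermediate (not isolated)
17 | 3-O-trimethylsilyl ether of 18 (upper unit 2R,3R,4R; lower unit 2R,3S) | C(c1ccccc1)Oc1ccc(cc1)[C@H]2Oc3cc(OCc4ccccc4)cc(OCc4ccccc4)c3[C@H](c5c(OCc6ccccc6)cc(OCc6ccccc6)c7c5O[C@H](c8ccc(OCc9ccccc9)c(OCc9ccccc9)c8)[C@@H](OCc8ccccc8)C7)[C@H]2O[Si](C)(C)C | intermediate (not isolated)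
18 | 5,7,4'-tri-O-benzylepiafzelechin-(4β→8)-3,5,7,3',4'-penta-O-benzylcatechin (upper unit 2R,3R,4R, 2,3-cis-3,4-trans, free 3-OH; lower unit 2R,3S) | C(c1ccccc1)Oc1ccc(cc1)[C@H]2Oc3cc(OCc4ccccc4)cc(OCc4ccccc4)c3[C@H](c5c(OCc6ccccc6)cc(OCc6ccccc6)c7c5O[C@H](c8ccc(OCc9ccccc9)c(OCc9ccccc9)c8)[C@@H](OCc8ccccc8)C7)[C@H]2O | intermediate
19 | Gambiriin C, epiafzelechin-(4β→8)-catechin (upper unit 2R,3R,4R; lower unit 2R,3S) | Oc1ccc([C@H]2Oc3cc(O)cc(O)c3[C@H](c3c(O)cc(O)c4c3O[C@H](c3ccc(O)c(O)c3)[C@@H](O)C4)[C@H]2O)cc1 | target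

**Step count and risks**

Total step count: 12. Longest linear sequence: 9 (steps 1, 2, 3, 5, 6, 7, 8, 11, 12).

Steps most likely to fail:

1. Step 11 (proposed new method). What may go wrong: a 1,2-hydride shift from C3 to the activated carbonyl carbon followed by loss of the C2 proton (aromatisation to a benzofuran); direct Friedel–Crafts attack of an arene on the activated aldehyde; or poor facial control in the shift (2,3-trans instead of 2,3-cis). Fallback (sets out from 11, returns at 18), known chemistry in which the pyran ring still arises by ring enlargement: alcohol 11 would be converted into its methanesulfonate F1 (MsCl, Et3N, CH2Cl2, 0 °C) and solvolysed under buffered ionising conditions (NaHCO3, aqueous hexafluoroisopropanol, 40 °C). Neighbouring-group participation of the electron-rich A-ring (phenonium ion) and opening of the bridged ion by water at the secondary carbon with inversion should enlarge the dihydrofuran to the pyran ring and give 5,7,4'-tri-O-benzylafzelechin F2 (2,3-trans). Dess–Martin oxidation would give the flavan-3-one F3, and L-Selectride reduction (THF, −78 °C, hydride anti to the 2-aryl group) would give 5,7,4'-tri-O-benzylepiafzelechin F4 (2,3-cis). Benzylic oxidation with DDQ in the presence of 2-ethoxyethanol would give the 4β-(2-ethoxyethoxy) derivative F5, and TMSOTf-catalysed coupling of F5 with 15 (CH2Cl2, −78 °C) would give 18.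

2. Step 5. What may go wrong: ionisation of the electron-rich 1-arylallyl ether under the reaction conditions, with erosion of the branched/linear ratio and of the enantiomeric purity, or slow turnover with the ortho-iodinated aryloxide. Fallback (sets out from 4 and 7, returns at 9): Sharpless asymmetric epoxidation of 4 (L-(+)-diethyl tartrate, Ti(OiPr)4, t-BuOOH, 4 Å MS, −20 °C) would give the (2S,3S)-epoxy alcohol F6. Ti(OiPr)4-mediated opening of F6 at the benzylic C3 by phenol 7 with inversion would give the (2S,3R)-3-aryloxy-1,2-diol F7. Deoxygenative olefination of the vicinal diol (I2, PPh3, imidazole, toluene, 80 °C) would give 9.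

3. Step 6. What may go wrong: capture of the aryl radical before cyclisation, 1,5-hydrogen transfer from the neighbouring benzyloxy group, or low trans selectivity. Fallback (sets out from 9, returns at 12): intramolecular Heck reaction of 9 (Pd(OAc)2, PPh3, Ag2CO3, MeCN, 70 °C) would give the 3-methylidene-2,3-dihydrobenzofuran F8. Hydroboration–oxidation (9-BBN, THF; NaOH, H2O2) from the face anti to the 2-aryl group would give the 2,3-cis alcohol F9. Dess–Martin oxidation would give the 2,3-cis aldehyde F10, and Et3N-mediated epimerisation at C3 (CH2Cl2, rt) would give the more stable trans aldehyde 12.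

**Further compounds**

F1 | step 11 | [(2S,3R)-4,6-bis(benzyloxy)-2-[4-(benzyloxy)phenyl]-2,3-dihydro-1-benzofuran-3-yl]methyl methanesulfonate | C(c1ccccc1)Oc1ccc(cc1)[C@H]1Oc2cc(OCc3ccccc3)cc(OCc3ccccc3)c2[C@@H]1COS(C)(=O)=O
F2 | step 11 | 5,7,4'-tri-O-benzylafzelechin, (2R,3S), 2,3-trans | O[C@H]1Cc2c(OCc3ccccc3)cc(OCc3ccccc3)cc2O[C@@H]1c1ccc(OCc2ccccc2)cc1
F3 | step 11 | (2R)-5,7-bis(benzyloxy)-2-[4-(benzyloxy)phenyl]chroman-3-one | O=C1Cc2c(OCc3ccccc3)cc(OCc3ccccc3)cc2O[C@@H]1c1ccc(OCc2ccccc2)cc1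
F4 | step 11 | 5,7,4'-tri-O-benzylepiafzelechin, (2R,3R), 2,3-cis | O[C@@H]1Cc2c(OCc3ccccc3)cc(OCc3ccccc3)cc2O[C@@H]1c1ccc(OCc2ccccc2)cc1
F5 | step 11 | 5,7,4'-tri-O-benzyl-4β-(2-ethoxyethoxy)epiafzelechin (2,3-cis-3,4-trans) | C(c1ccccc1)Oc1ccc(cc1)[C@H]2Oc3cc(OCc4ccccc4)cc(OCc4ccccc4)c3[C@H](OCCOCC)[C@H]2O
F6 | step 5 | {(2S,3S)-3-[4-(benzyloxy)phenyl]oxiran-2-yl}methanol | OC[C@@H]1O[C@H]1c1ccc(OCc2ccccc2)cc1
F7 | step 5 | (2S,3R)-3-[3,5-bis(benzyloxy)-2-iodophenoxy]-3-[4-(benzyloxy)phenyl]propane-1,2-diol | OC[C@H](O)[C@H](Oc1cc(OCc2ccccc2)cc(OCc2ccccc2)c1I)c1ccc(OCc2ccccc2)cc1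
F8 | step 6 | (2R)-4,6-bis(benzyloxy)-2-[4-(benzyloxy)phenyl]-3-methylidene-2,3-dihydro-1-benzofuran (C2 has the same spatial arrangement as in 12) | C(c1ccccc1)Oc1ccc(cc1)[C@H]1Oc2cc(OCc3ccccc3)cc(OCc3ccccc3)c2C1=C
F9 | step 6 | [(2S,3S)-4,6-bis(benzyloxy)-2-[4-(benzyloxy)phenyl]-2,3-dihydro-1-benzofuran-3-yl]methanol (2,3-cis) | C(c1ccccc1)Oc1ccc(cc1)[C@H]1Oc2cc(OCc3ccccc3)cc(OCc3ccccc3)c2[C@H]1CO
F10 | step 6 | (2S,3R)-4,6-bis(benzyloxy)-2-[4-(benzyloxy)phenyl]-2,3-dihydro-1-benzofuran-3-carbaldehyde (2,3-cis) | C(c1ccccc1)Oc1ccc(cc1)[C@H]1Oc2cc(OCc3ccccc3)cc(OCc3ccccc3)c2[C@H]1C=O
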